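## Structural features

The target 20 is a trimer of three six-membered carbocycles joined by two CH2 bridges: a central aromatic ring A and two dearomatised outer rings B and C. Ring A is a fully substituted phloroglucinol in which the butanoyl-bearing carbon is flanked by two hydroxylated carbons, each bridge-bearing carbon lies between two hydroxylated carbons, and the third hydroxyl sits between the two bridges. Rings B and C are acylfilicinic acid units (4,4-dimethylcyclohexane-1,3,5-triones drawn as dienols), each attached through the ring carbon between two oxygenated carbons and each carrying an acyl group (acetyl in ring B, propanoyl in ring C) on the other such carbon. There is no stereocentre, so no stereocentres stand next to each other; the only quaternary carbons are the two CMe2 groups, and what must be controlled is connectivity. Fragile elements are the two aryl–CH2–enol bridges (they fragment through quinone methides in base once a ring A hydroxyl is free, or by ipso-protonation in strong acid), the β-triketones (open to retro-Claisen cleavage) and the oxidisable free polyphenol. The real difficulty is that rings B and C differ by a single CH2 group remote from ring A, so the two arms must be told apart before the rings exist, and that each outer ring needs a quaternary carbon and an acyl group in a fixed 1,3-relationship. The key step uses the fact that in rings B and C the CMe2 carbon with its two neighbouring carbonyl carbons is a dimethylmalonyl unit, while the bridge-bearing carbon, the oxygenated carbon next to it and the acyl-bearing carbon are the α′, carbonyl and α carbons of a β-methoxy enone whose enol ether carbon becomes the side-chain carbonyl.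

## Logic of the disconnections

20 ⇒ 19. The three phenolic O–H bonds of ring A are traced back to O–CH3 bonds. Ring A must carry no acidic proton during the enolate chemistry, and as long as it is etherified the quinone methide route to bridge scrambling is closed. The forward step must cleave three aryl methyl ethers without breaking a bridge; this is eased by having the deactivating butanoyl group already on ring A.

19 ⇒ 17 + 18. The aryl–carbonyl bond of the butanoyl group is cut. Its α-methylene is enolisable and could not be carried through the enolate step, so the acyl group has to come after the annulation. 17 offers only one unsubstituted nucleophilic carbon, so regiochemistry is not in question. The forward acylation must work at a carbon flanked by two methoxy groups and tolerate four enolic hydroxyls.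

17 ⇒ 13 + 14 (two molecules). Four C–C bonds are cut: in each of rings B and C, the bond from the bridge-bearing carbon to one carbonyl carbon next to CMe2, and the bond from the acyl-bearing carbon to the other. This removes both dearomatised rings, both quaternary carbons and both acyl side chains in one operation, and encodes acetyl versus propanoyl as methyl versus ethyl on an enol ether. The forward step must deprotonate α′ and not γ, acylate on carbon, take up exactly one molecule of 14 per arm (two in all), and close through carbon.

13 ⇒ 12 + 7. The bond between the benzylic carbon and the future α′ carbon of the propanoyl arm is cut. The benzylic cation derived from 12 is exceptionally stabilised by its three ring alkoxy groups, and 7 delivers the whole arm with its enol ether regiochemistry already fixed. The forward step must ionise the benzylic alcohol under catalytic acid without harming the arm already present.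

12 ⇒ 11. The benzylic alcohol is traced back to a formyl group. This is what differentiates the arms: one benzylic carbon is ionisable while the other is parked at the aldehyde level, so the two arms are installed in sequence. A symmetrical bis-electrophile would have to be desymmetrised statistically with two different nucleophiles. The forward reduction must spare the vinylogous ester.

11 ⇒ 10 + 3. The same kind of benzylic C–C bond is cut for the acetyl arm. The demand is chemoselectivity: the cation must be formed and trapped while the formyl group stays untouched.

10 ⇒ 8. The aryl–CHO bond is cut. The ring carbon between two methoxy groups is the natural site of directed metalation, so the formyl group enters at the only position that places the two benzylic carbons on either side of one methoxy group. The forward step needs a dianion (alkoxide plus aryllithium), which is 9.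

7 ⇒ 6 ⇒ 5 ⇒ 4, and 3 ⇒ 2 ⇒ 1. The O–Si bonds are cut back to the α′-enolates 6 and 2, and for 5 the enol ether C–O bond is cut back to 4. Conjugate addition to an ynone fixes which carbonyl of the 1,3-dicarbonyl unit is masked, which O-methylation of an unsymmetrical diketone would not. The forward enolisations must be kinetic (α′ methyl, not γ).

## Other disconnections considered

Alternative 1: The cut runs through ring A: both ring bonds of the phenol carbon between the arms, and the ring bond between the alkyne-derived ethoxy-bearing carbon and the unsubstituted CH. Forward, cyclobutenone A2 and ynol ether A3 would be heated in toluene (Danheiser benzannulation). Opening of A2 to a vinylketene, (2+2) cycloaddition with A3, a second four-electron opening and a six-electron closure would give phenol A1.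
- In favour: the two arms of A1 end in different groups (ester, silyl ether) by construction, the pentasubstituted ring is formed with full regiocontrol, and the step needs heat only.
- Against: A2 and A3 each need several steps of their own. A1 has two ethyl ethers and one free phenol, so a second protecting-group operation is needed. Both arms must still be taken to vinylogous esters by different sequences, and rings B and C and the butanoyl group are still to come.
- Comparison: on arm differentiation it is the equal of the chosen plan (both are non-statistical). On mechanistic predictability of its own key step it is the better, since the pericyclic cascade is better understood than step 8. On step economy it is clearly worse, because it spends its key step on a ring that 8 supplies ready-made.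

Alternative 2: The cut removes the two ring A bonds that join each bridge-bearing carbon to the hydroxylated carbon next to the unsubstituted CH. Forward, ketone A5, as its enamine or magnesium enolate, would be C-acylated at both α-carbons by malonyl dichloride A6 to give the des-butyryl trimer A4. A5 would come from two successive conjugate additions of acetylfilicinic acid A8 and propanoylfilicinic acid A9 to penta-1,4-dien-3-one A7.
- In favour: rings B and C arrive intact from known acylfilicinic acids, ring A needs no protecting group, and A4 is one acylation away from 20.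
- Against: simple ketones and A6 normally close through oxygen to pyranone-type lactones. A6 has acidic hydrogens and can lose HCl to a ketene. The four enolic hydroxyls of A5 consume base and acylating agent. A7 polymerises readily, and the two different additions to it must still be done in sequence. The final acylation would be on the unprotected, bridge-labile A4.
- Comparison: on step economy it is the better. On mechanism it is weaker: in the chosen plan 14 cannot form a ketene, the nucleophilic carbons are defined by the vinylogous ester, and the gem-dimethyl group favours closure. On protecting groups it is the better in number but worse in safety of the last step.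

Alternative 3: The cut removes one C–CH3 bond at the quaternary carbon of ring B and one of ring C. Forward, the all-aromatic trimer A11 would be treated with MeI and NaOMe in MeOH to give A10, which is the same compound as 19.
- In favour: C-methylation of acylphloroglucinols to acylfilicinic acids is long-established, the reagents are simple, the intermediates are robust aromatics, and the route joins the chosen one at 19.
- Against: in A11 every outer-ring carbon is substituted, so methylation must occur at the methyl-bearing carbon and not at the bridge-bearing carbon or at one of six phenolic oxygens. The outer rings of A11 are free phenols attached through CH2, so NaOMe can fragment the bridges. A11 itself must still be assembled with two different outer rings.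
- Comparison: on step economy and reagent simplicity it is the equal or the better. On site selectivity it is weaker: the chosen plan introduces the quaternary carbon as part of 14, so the question of where a methyl group goes never arises. On the endgame the two are equal.

Key step: step 8

Assumption: 1, 4, 8, 14 and 18 are taken as commercial. The enol ether double bonds are drawn E, but either geometry would serve because step 8 erases it, and rings B and C are drawn as one of their freely interconverting enol tautomers.

## Route

Step 1
Reactants: 1 (E)-4-methoxypent-3-en-2-one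
Product: 3 (3E)-4-methoxy-2-(trimethylsilyloxy)penta-1,3-diene, via lithium pentadienolate 2 (not isolated)
Conditions: LiN(i-Pr)2, THF, −78 °C; Me3SiCl, −78 °C → rt; distillation
Reagents that add atoms: chlorotrimethylsilane, C[Si](C)(C)Cl
Why: Kinetic deprotonation of a β-alkoxy enone by a lithium amide occurs at the α′ methyl (cross-conjugated dienolate) and O-silylation gives the 2-silyloxy diene, as in the preparation of Danishefsky-type dienes; the enol ether geometry is not touched.

Step 2
Reactants: 4 hex-3-yn-2-one
Product: 5 (E)-4-methoxyhex-3-en-2-one
Conditions: MeOH (3 equiv), PMe3 (10 mol %), CH2Cl2, 0 °C → rt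
Reagents that add atoms: methanol, CO
Why: Phosphine-catalysed conjugate addition of an alcohol to an ynone places the methoxy group on the β-carbon only, so the ethyl-bearing carbon is the masked one, and should give mainly the thermodynamically favoured E enol ether.

Step 3
Reactants: 5 (E)-4-methoxyhex-3-en-2-one
Product: 7 (3E)-4-methoxy-2-(trimethylsilyloxy)hexa-1,3-diene, via lithium hexadienolate 6 (not isolated)
Conditions: LiN(i-Pr)2, THF, −78 °C; Me3SiCl, −78 °C → rt; distillation
Reagents that add atoms: chlorotrimethylsilane, C[Si](C)(C)Cl
Why: As in step 1, kinetic enolisation removes a proton from the α′ methyl and not from the γ methylene, and the enolate is trapped on oxygen.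

Step 4
Reactants: 8 (2,4,6-trimethoxyphenyl)methanol
Product: 10 3-(hydroxymethyl)-2,4,6-trimethoxybenzaldehyde, via dilithiated alkoxide 9 (not isolated)
Conditions: n-BuLi (2.2 equiv), TMEDA, THF, 0 °C → rt; DMF, −78 °C → rt; H2O
Reagents that add atoms: N,N-dimethylformamide, CN(C)C=O
Why: The first equivalent of n-BuLi forms the alkoxide and the second metalates the ring carbon flanked by two methoxy groups (directed ortho-metalation); formylation by DMF (Bouveault-type) leaves one benzylic carbon at the alcohol level and the other at the aldehyde level.

Step 5
Reactants: 10 3-(hydroxymethyl)-2,4,6-trimethoxybenzaldehyde; 3 (3E)-4-methoxy-2-(trimethylsilyloxy)penta-1,3-diene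
Product: 11 3-[(4E)-5-methoxy-3-oxohex-4-en-1-yl]-2,4,6-trimethoxybenzaldehyde
Conditions: 3 (2.2 equiv), Me3SiOTf (10 mol %), CH2Cl2, −78 → −40 °C; aq NaHCO3
Reagents that add atoms: none
Why: Me3SiOTf ionises the 2,4,6-trialkoxybenzyl alcohol to a strongly stabilised cation that is captured at the terminal carbon of the silyl dienol ether (Mukaiyama-type SN1 benzylation), and loss of the silyl group returns the β-methoxy enone; the hindered, donor-conjugated formyl group should not be activated by a catalytic silyl triflate at low temperature.

Step 6
Reactants: 11 3-[(4E)-5-methoxy-3-oxohex-4-en-1-yl]-2,4,6-trimethoxybenzaldehyde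
Product: 12 (4E)-1-[3-(hydroxymethyl)-2,4,6-trimethoxyphenyl]-5-methoxyhex-4-en-3-one
Conditions: NaBH4, MeOH–THF, −20 → 0 °C
Reagents that add atoms: none
Why: Chemoselective hydride reduction: NaBH4 reduces the aryl aldehyde but should leave the vinylogous ester carbonyl, whose electrophilicity is lowered by the β-methoxy group.

Step 7
Reactants: 12 (4E)-1-[3-(hydroxymethyl)-2,4,6-trimethoxyphenyl]-5-methoxyhex-4-en-3-one; 7 (3E)-4-methoxy-2-(trimethylsilyloxy)hexa-1,3-diene
Product: 13 (4E)-5-methoxy-1-{2,4,6-trimethoxy-3-[(4E)-5-methoxy-3-oxohept-4-en-1-yl]phenyl}hex-4-en-3-one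
Conditions: 7 (2.2 equiv), Me3SiOTf (10 mol %), CH2Cl2, −78 °C; aq NaHCO3
Reagents that add atoms: none
Why: The same SN1 benzylation as in step 5; the silyl dienol ether is far more nucleophilic than the free ring A carbon or the push-pull alkene of the first arm, so the cation should be trapped at the diene terminus only.

Step 8
Reactants: 13 (4E)-5-methoxy-1-{2,4,6-trimethoxy-3-[(4E)-5-methoxy-3-oxohept-4-en-1-yl]phenyl}hex-4-en-3-one; 14 2,2-dimethylpropanedioyl dichloride (dimethylmalonyl dichloride; two molecules are consumed: one for each arm)
Product: 17 2-[(5-acetyl-2,6-dihydroxy-3,3-dimethyl-4-oxocyclohexa-1,5-dien-1-yl)methyl]-4-[(2,6-dihydroxy-3,3-dimethyl-4-oxo-5-propanoylcyclohexa-1,5-dien-1-yl)methyl]-1,3,5-trimethoxybenzene, via bis(bromomagnesium) dienolate 15 (not isolated), via bis(acyl chloride) 16 (not isolated)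
Conditions: LiN(i-Pr)2 (2.2 equiv), THF, −78 °C; MgBr2·OEt2 (2.4 equiv); cannulated into 14 (6 equiv, of which 2 equiv are incorporated), THF, −78 °C; i-Pr2NEt (5 equiv), −78 °C → rt; 1 M HCl; NaOMe, MeOH, 0 °C; 1 M HCl
Reagents that add atoms: 2,2-dimethylpropanedioyl dichloride (second molecule of 14 for the second arm), CC(C)(C(Cl)=O)C(Cl)=O
Why: Proposed new method: LiN(i-Pr)2 removes the α′ proton of each arm kinetically (cross-conjugated dienolate, Stork–Danheiser regiochemistry), MgBr2 gives the magnesium enolate 15, and inverse addition to excess 14 acylates each α′ carbon once, so that two molecules of 14 are taken up and 16 results; i-Pr2NEt and the MgBr2 still present then turn each new 1,3-diketone into its chelated dienolate, whose enol ether α-carbon attacks the tethered acid chloride, and chloride removes the O-methyl group from the resulting oxocarbenium ion as MeCl to leave the acyl triketone. The closest known reactions are C-acylation of kinetic α′-enolates of vinylogous esters by acid chlorides and intramolecular C-acylation of enol ethers, which have not been run in tandem on a malonyl dichloride. Ring B and ring C are each closed by a 6-(enolexo)-exo-trig attack of the enol ether carbon on the acyl chloride. No stereocentre is created, since every new ring carbon ends up trigonal or as the symmetrically substituted CMe2. The step needs α′ over γ deprotonation (kinetic conditions at −78 °C), carbon over oxygen acylation at α′ (magnesium counter-ion, inverse addition), exactly one molecule of 14 per arm with no arm-to-arm linking (excess of 14, gem-dimethyl effect on closure) and carbon over oxygen in the ring closure (both oxygens tied into the magnesium chelate). 14 has no α-hydrogen and cannot form a ketene, and ring A as its trimethyl ether offers neither acidic protons nor a quinone methide pathway. The acid and NaOMe work-up cleaves O-acylated by-products and should let a seco-ester or enol lactone isomer close to the same ring by Claisen condensation.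

Step 9
Reactants: 17 2-[(5-acetyl-2,6-dihydroxy-3,3-dimethyl-4-oxocyclohexa-1,5-dien-1-yl)methyl]-4-[(2,6-dihydroxy-3,3-dimethyl-4-oxo-5-propanoylcyclohexa-1,5-dien-1-yl)methyl]-1,3,5-trimethoxybenzene; 18 butanoyl chloride
Product: 19 1-{3-[(5-acetyl-2,6-dihydroxy-3,3-dimethyl-4-oxocyclohexa-1,5-dien-1-yl)methyl]-5-[(2,6-dihydroxy-3,3-dimethyl-4-oxo-5-propanoylcyclohexa-1,5-dien-1-yl)methyl]-2,4,6-trimethoxyphenyl}butan-1-one
Conditions: 18 (3 equiv), TiCl4 (6 equiv), CH2Cl2, −20 → 0 °C; 1 M HCl; K2CO3, MeOH, 0 °C
Reagents that add atoms: none
Why: Friedel–Crafts acylation: ring A has a single unsubstituted carbon, activated by three methoxy groups, and the triketone rings have no free carbon; enol butanoates formed on oxygen are cleaved by the methanolic K2CO3 work-up, during which the ring A ethers block base-induced bridge fragmentation.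

Step 10
Reactants: 19 1-{3-[(5-acetyl-2,6-dihydroxy-3,3-dimethyl-4-oxocyclohexa-1,5-dien-1-yl)methyl]-5-[(2,6-dihydroxy-3,3-dimethyl-4-oxo-5-propanoylcyclohexa-1,5-dien-1-yl)methyl]-2,4,6-trimethoxyphenyl}butan-1-one
Product: 20 1-{3-[(5-acetyl-2,6-dihydroxy-3,3-dimethyl-4-oxocyclohexa-1,5-dien-1-yl)methyl]-5-[(2,6-dihydroxy-3,3-dimethyl-4-oxo-5-propanoylcyclohexa-1,5-dien-1-yl)methyl]-2,4,6-trihydroxyphenyl}butan-1-one
Conditions: BBr3 (8 equiv), CH2Cl2, −78 → 0 °C; MeOH, then H2O
Reagents that add atoms: none
Why: Lewis acid cleavage of the three aryl methyl ethers: the two flanking the butanoyl group are assisted by chelation, the third is twisted out of conjugation by its two benzylic neighbours and is therefore basic, and the acyl group deactivates ring A against ipso-protonation at the bridges.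

## Compound list

1 | (E)-4-methoxypent-3-en-2-one | CC(=O)/C=C(/OC)C | starting material
2 | lithium (3E)-4-methoxypenta-1,3-dien-2-olate (not isolated) | C=C(O[Li])/C=C(/OC)C | intermediate
3 | (3E)-4-methoxy-2-(trimethylsilyloxy)penta-1,3-diene | C=C(O[Si](C)(C)C)/C=C(/OC)C | intermediate
4 | hex-3-yn-2-one | CC(=O)C#CCC | starting material
5 | (E)-4-methoxyhex-3-en-2-one | CC(=O)/C=C(/OC)CC | intermediate
6 | lithium (3E)-4-methoxyhexa-1,3-dien-2-olate (not isolated) | C=C(O[Li])/C=C(/OC)CC | intermediate
7 | (3E)-4-methoxy-2-(trimethylsilyloxy)hexa-1,3-diene | C=C(O[Si](C)(C)C)/C=C(/OC)CC | intermediate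
8 | (2,4,6-trimethoxyphenyl)methanol | COc1cc(OC)c(CO)c(OC)c1 | starting material
9 | lithium (3-lithio-2,4,6-trimethoxyphenyl)methanolate (not isolated) | [Li]OCc1c(OC)cc(OC)c([Li])c1OC | intermediate
10 | 3-(hydroxymethyl)-2,4,6-trimethoxybenzaldehyde | COc1cc(OC)c(C=O)c(OC)c1CO | intermediate
11 | 3-[(4E)-5-methoxy-3-oxohex-4-en-1-yl]-2,4,6-trimethoxybenzaldehyde | COc1cc(OC)c(C=O)c(OC)c1CCC(=O)/C=C(/OC)C | intermediate
12 | (4E)-1-[3-(hydroxymethyl)-2,4,6-trimethoxyphenyl]-5-methoxyhex-4-en-3-one | COc1cc(OC)c(CO)c(OC)c1CCC(=O)/C=C(/OC)C | intermediate
13 | (4E)-5-methoxy-1-{2,4,6-trimethoxy-3-[(4E)-5-methoxy-3-oxohept-4-en-1-yl]phenyl}hex-4-en-3-one | COc1cc(OC)c(CCC(=O)/C=C(/OC)C)c(OC)c1CCC(=O)/C=C(/OC)CC | intermediate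
14 | 2,2-dimethylpropanedioyl dichloride (dimethylmalonyl dichloride) | CC(C)(C(Cl)=O)C(Cl)=O | starting material
15 | bis(bromomagnesium) bis-dienolate of 13, both α′ carbons deprotonated (not isolated; geometry of the new enolate double bonds undefined and of no consequence) | COc1cc(OC)c(CC=C(O[Mg]Br)/C=C(/OC)C)c(OC)c1CC=C(O[Mg]Br)/C=C(/OC)CC | intermediate
16 | 13 carrying a 3-chloro-2,2-dimethyl-3-oxopropanoyl group on each α′ carbon (not isolated; the two α′ carbons are epimerisable 1,3-diketone methines, no configuration implied) | COc1cc(OC)c(CC(C(=O)C(C)(C)C(Cl)=O)C(=O)/C=C(/OC)C)c(OC)c1CC(C(=O)C(C)(C)C(Cl)=O)C(=O)/C=C(/OC)CC | intermediate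
17 | 2-[(5-acetyl-2,6-dihydroxy-3,3-dimethyl-4-oxocyclohexa-1,5-dien-1-yl)methyl]-4-[(2,6-dihydroxy-3,3-dimethyl-4-oxo-5-propanoylcyclohexa-1,5-dien-1-yl)methyl]-1,3,5-trimethoxybenzene | COc1cc(OC)c(CC2=C(O)C(C)(C)C(=O)C(C(C)=O)=C2O)c(OC)c1CC1=C(O)C(C)(C)C(=O)C(C(=O)CC)=C1O | intermediate
18 | butanoyl chloride | CCCC(Cl)=O | starting material
19 | 1-{3-[(5-acetyl-2,6-dihydroxy-3,3-dimethyl-4-oxocyclohexa-1,5-dien-1-yl)methyl]-5-[(2,6-dihydroxy-3,3-dimethyl-4-oxo-5-propanoylcyclohexa-1,5-dien-1-yl)methyl]-2,4,6-trimethoxyphenyl}butan-1-one | CCCC(=O)c1c(OC)c(CC2=C(O)C(C)(C)C(=O)C(C(C)=O)=C2O)c(OC)c(CC2=C(O)C(C)(C)C(=O)C(C(=O)CC)=C2O)c1OC | intermediate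
20 | 1-{3-[(5-acetyl-2,6-dihydroxy-3,3-dimethyl-4-oxocyclohexa-1,5-dien-1-yl)methyl]-5-[(2,6-dihydroxy-3,3-dimethyl-4-oxo-5-propanoylcyclohexa-1,5-dien-1-yl)methyl]-2,4,6-trihydroxyphenyl}butan-1-one (CNP0325527.0) | CCCC(=O)c1c(O)c(CC2=C(O)C(C)(C)C(=O)C(C(C)=O)=C2O)c(O)c(CC2=C(O)C(C)(C)C(=O)C(C(=O)CC)=C2O)c1O | target

## Step count and least certain steps

Total: 10 steps. Longest linear sequence: 7 steps (8 → 20 through steps 4 to 10); steps 1 and 2–3 are side branches that supply 3 and 7.

**Step 8 (key step, proposed new method).** What may go wrong: acylation of the α′-enolate on oxygen instead of carbon, ring closure through the enol oxygen to an enol lactone, or linking of two arms or two molecules by one molecule of 14. The cause is that a hindered, doubly electrophilic acid chloride meets an ambident enolate, and the second acylation relies on a weakly nucleophilic enol ether carbon. The fallback uses known chemistry, sets out from 13 and comes back at 17. 13 is converted into its magnesium bis-enolate as in the first stage of step 8 and C-acylated with methyl 3-chloro-2,2-dimethyl-3-oxopropanoate (one molecule per arm), which can react only once, to give the bis(α′-acyl) diester F1. 1 M HCl in THF hydrolyses both enol ethers to the bis(3,5,7-triketo ester) F2. NaOMe in MeOH (or KOt-Bu in THF) then closes both rings by intramolecular Claisen condensation of the doubly activated methylene on the ester; the aldol mode is blocked by the quaternary carbon, so 17 is the only six-membered product.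

**Step 5.** What may go wrong: activation of the formyl group toward the silyl dienol ether (aldol or hetero-Diels–Alder addition) in competition with ionisation of the alcohol, and protodesilylation of 3 by adventitious triflic acid. The fallback sets out from 8 and 3 and comes back at 12. 8 is benzylated with 3 under the conditions of step 5, where no carbonyl electrophile is present, to give the mono-arm ketone F3. N-Bromosuccinimide in MeCN at −40 °C brominates one of the two equivalent free ring A positions to give the aryl bromide F4. Stille coupling with Bu3SnCH2OH and the zerovalent palladium complex Pd(PPh3)4 in dioxane installs the hydroxymethyl group and gives 12, so that step 6 is no longer needed.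

**Step 9.** What may go wrong: stalling of C-acylation at the doubly flanked ring A carbon while the enol oxygens are acylated instead, or ipso attack with loss of a bridge under the Lewis acid. The fallback sets out from 17 and comes back at 20. BBr3 first frees ring A to give the des-butyryl trimer F5 (the same compound as A4). Its far more nucleophilic free phloroglucinol ring is then acylated under Houben–Hoesch conditions (butyronitrile, ZnCl2, HCl, Et2O, 0 °C, then hydrolysis of the ketimine), which need no strong Lewis acid; step 10 falls away.

**Step 10.** What may go wrong: acid-mediated fragmentation at the methylene bridges, loss of the butanoyl group, or cyclodehydration between a freed ring A hydroxyl and a neighbouring enol to a xanthene-type ether. The fallback sets out from 19 and comes back at 20. BCl3 at −78 → 0 °C, bound to the butanoyl carbonyl, removes only the two flanking methyl groups and gives the mono-methyl ether F6. The remaining, twisted methoxy group is then cleaved by SN2 attack of iodide with Me3SiCl and NaI in MeCN, which avoids the strong Lewis acid.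

## Further compounds

F1 | step 8 | 13 carrying a 3-methoxy-2,2-dimethyl-3-oxopropanoyl group on each α′ carbon (epimerisable methines, no configuration implied) | COc1cc(OC)c(CC(C(=O)C(C)(C)C(=O)OC)C(=O)/C=C(/OC)C)c(OC)c1CC(C(=O)C(C)(C)C(=O)OC)C(=O)/C=C(/OC)CC
F2 | step 8 | bis(3,5,7-triketo ester) from hydrolysis of both enol ethers of F1 (epimerisable methines, no configuration implied) | COc1cc(OC)c(CC(C(=O)C(C)(C)C(=O)OC)C(=O)CC(C)=O)c(OC)c1CC(C(=O)C(C)(C)C(=O)OC)C(=O)CC(=O)CC
F3 | step 5 | (4E)-5-methoxy-1-(2,4,6-trimethoxyphenyl)hex-4-en-3-one | COc1cc(OC)c(CCC(=O)/C=C(/OC)C)c(OC)c1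
F4 | step 5 | (4E)-1-(3-bromo-2,4,6-trimethoxyphenyl)-5-methoxyhex-4-en-3-one | COc1cc(OC)c(CCC(=O)/C=C(/OC)C)c(OC)c1Br
F5 | step 9 | 2-[(5-acetyl-2,6-dihydroxy-3,3-dimethyl-4-oxocyclohexa-1,5-dien-1-yl)methyl]-4-[(2,6-dihydroxy-3,3-dimethyl-4-oxo-5-propanoylcyclohexa-1,5-dien-1-yl)methyl]benzene-1,3,5-triol | Oc1cc(O)c(CC2=C(O)C(C)(C)C(=O)C(C(C)=O)=C2O)c(O)c1CC1=C(O)C(C)(C)C(=O)C(C(=O)CC)=C1O
F6 | step 10 | 1-{3-[(5-acetyl-2,6-dihydroxy-3,3-dimethyl-4-oxocyclohexa-1,5-dien-1-yl)methyl]-5-[(2,6-dihydroxy-3,3-dimethyl-4-oxo-5-propanoylcyclohexa-1,5-dien-1-yl)methyl]-2,6-dihydroxy-4-methoxyphenyl}butan-1-one | CCCC(=O)c1c(O)c(CC2=C(O)C(C)(C)C(=O)C(C(C)=O)=C2O)c(OC)c(CC2=C(O)C(C)(C)C(=O)C(C(=O)CC)=C2O)c1O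
A1 | alternative 1 | methyl 3-[3-(3-(tert-butyldimethylsilyloxy)propyl)-4,6-diethoxy-2-hydroxyphenyl]propanoate | Oc1c(CCCO[Si](C)(C)C(C)(C)C)c(OCC)cc(OCC)c1CCC(=O)OC
A2 | alternative 1 | methyl 3-(2-ethoxy-4-oxocyclobut-2-en-1-yl)propanoate (racemic) | CCOC1=CC(=O)C1CCC(=O)OC
A3 | alternative 1 | tert-butyl[(5-ethoxypent-4-yn-1-yl)oxy]dimethylsilane | CCOC#CCCCO[Si](C)(C)C(C)(C)C
A4 | alternative 2 | 2-[(5-acetyl-2,6-dihydroxy-3,3-dimethyl-4-oxocyclohexa-1,5-dien-1-yl)methyl]-4-[(2,6-dihydroxy-3,3-dimethyl-4-oxo-5-propanoylcyclohexa-1,5-dien-1-yl)methyl]benzene-1,3,5-triol | Oc1cc(O)c(CC2=C(O)C(C)(C)C(=O)C(C(C)=O)=C2O)c(O)c1CC1=C(O)C(C)(C)C(=O)C(C(=O)CC)=C1O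
A5 | alternative 2 | 1-(5-acetyl-2,6-dihydroxy-3,3-dimethyl-4-oxocyclohexa-1,5-dien-1-yl)-5-(2,6-dihydroxy-3,3-dimethyl-4-oxo-5-propanoylcyclohexa-1,5-dien-1-yl)pentan-3-one | O=C(CCC1=C(O)C(C)(C)C(=O)C(C(C)=O)=C1O)CCC1=C(O)C(C)(C)C(=O)C(C(=O)CC)=C1O
A6 | alternative 2 | propanedioyl dichloride (malonyl dichloride) | O=C(Cl)CC(Cl)=O
A7 | alternative 2 | penta-1,4-dien-3-one | C=CC(=O)C=C
A8 | alternative 2 | 2-acetyl-3,5-dihydroxy-6,6-dimethylcyclohexa-2,4-dien-1-one (acetylfilicinic acid) | CC(=O)C1=C(O)C=C(O)C(C)(C)C1=O
A9 | alternative 2 | 3,5-dihydroxy-6,6-dimethyl-2-propanoylcyclohexa-2,4-dien-1-one (propanoylfilicinic acid) | CCC(=O)C1=C(O)C=C(O)C(C)(C)C1=O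
A10 | alternative 3 | 1-{3-[(5-acetyl-2,6-dihydroxy-3,3-dimethyl-4-oxocyclohexa-1,5-dien-1-yl)methyl]-5-[(2,6-dihydroxy-3,3-dimethyl-4-oxo-5-propanoylcyclohexa-1,5-dien-1-yl)methyl]-2,4,6-trimethoxyphenyl}butan-1-one (identical with 19) | CCCC(=O)c1c(OC)c(CC2=C(O)C(C)(C)C(=O)C(C(C)=O)=C2O)c(OC)c(CC2=C(O)C(C)(C)C(=O)C(C(=O)CC)=C2O)c1OC
A11 | alternative 3 | 1-{3-[(3-acetyl-2,4,6-trihydroxy-5-methylphenyl)methyl]-5-[(2,4,6-trihydroxy-3-methyl-5-propanoylphenyl)methyl]-2,4,6-trimethoxyphenyl}butan-1-one | CCCC(=O)c1c(OC)c(Cc2c(O)c(C)c(O)c(C(C)=O)c2O)c(OC)c(Cc2c(O)c(C)c(O)c(C(=O)CC)c2O)c1OC
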